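## Retrosynthetic overview

1. Target 10, octadecyl 3-(2,4-dihydroxy-3-methoxyphenyl)propanoate (no stereocentre), is cut at the ester into methyl ester 8 and octadecan-1-ol 9.
2. The feature used: ring atoms C-2 (OH), C-3 (OMe) and C-4 (OH) are the enol form of a 2-methoxycyclohexane-1,3-dione, and the propanoate arm on C-1 is the same three-carbon unit as ring atoms C-6, C-5, C-4. Arene 8 therefore comes from dione 7 by loss of H2, and 7 from a methine carrying two identical propanoate arms.
3. Key disconnection C-3–C-4: dione 7 from keto diester 5 by Claisen closure of the only ring, the six-membered carbocycle that later becomes the arene.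
4. Keto diester 5 comes from triester 4 (Krapcho), and 4 from methyl 4-methoxy-3-oxobutanoate 1 and two molecules of methyl acrylate 2 (double Michael). The C-3 methoxy group is carried in with 1.
5. Ring order: one ring, closed in step 3 and aromatized in step 4.

Key step: step 3

Remark: the 1,3-diones are drawn as one enol tautomer; the only stereocentre on the way (C-1 of 7) is racemic and disappears on aromatization.

## Route

Step 1
Reactants: 1 methyl 4-methoxy-3-oxobutanoate; 2 methyl acrylate
Product: 4 trimethyl 3-(2-methoxyacetyl)pentane-1,3,5-tricarboxylate, via mono-Michael adduct 3 (not isolated)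
Conditions: 2 (2.3 equiv), DBU (0.2 equiv), MeCN, 0 °C → rt
Reagents that add atoms: none
Why: Double Michael addition, in which the methylene between the two carbonyls of 1 (pKa about 11) is the only carbon that the catalytic amidine base deprotonates and adds twice to the acrylate, while the non-nucleophilic base avoids the retro-Claisen loss of the methoxyacetyl group that alkoxides cause once this carbon is quaternary; no stereocentre arises.

Step 2
Reactants: 4 trimethyl 3-(2-methoxyacetyl)pentane-1,3,5-tricarboxylate
Product: 5 dimethyl 4-(2-methoxyacetyl)heptanedioate
Conditions: LiCl (3 equiv), H2O (2 equiv), DMSO, 150 °C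
Reagents that add atoms: none
Why: Krapcho dealkoxycarbonylation, in which chloride demethylates the ester next to the ketone, the resulting β-keto carboxylate loses CO2 at once and water protonates the enolate, whereas the two unactivated propanoate esters lack this decarboxylative drive and should survive; the new methine carries two identical arms and is not a stereocentre.

Step 3
Reactants: 5 dimethyl 4-(2-methoxyacetyl)heptanedioate
Product: 7 methyl 3-(4-hydroxy-3-methoxy-2-oxocyclohex-3-en-1-yl)propanoate (racemic), via sodium dione enolate 6 (not isolated)
Conditions: NaOMe (2.5 equiv), MeOH, reflux; then 2 M aq. HCl, 0 °C (pH 2)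
Reagents that add atoms: none
Why: This is an intramolecular Claisen condensation, the classical closure of 5-oxoalkanoates to cyclohexane-1,3-diones: methoxide reversibly deprotonates the ketone at its methoxymethyl carbon, this carbon (future C-3) adds to one ester carbonyl (future C-4), methoxide leaves, and the new 1,3-dione is at once deprotonated to enolate 6. The six-membered carbocycle closes in a 6-(enolendo)-exo-trig acyl substitution. Ring carbon C-1 becomes a stereocentre only because the two arms now differ; nothing controls it, 7 is racemic, and the centre is erased in step 4. The step needs enolization at CH2OMe and not at the methine (whose enolate could only close a four-membered ring), C-acylation by the ketone enolate and not Dieckmann closure between the two arms, and a single ring closure. The ketone α-CH2 is several pKa units more acidic than an ester α-CH2, every condensation is reversible in NaOMe/MeOH, and the dione enolate (conjugate acid pKa about 5) lies well below the β-keto ester enolate (pKa about 11) of a Dieckmann product, so the mixture should drain into 6; a second closure from C-3 onto the remaining ester would give a non-enolizable bridged trione that methoxide reopens. Since the two arms are identical, either one gives the same ring, and the unused arm is the propanoate chain.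

Step 4
Reactants: 7 methyl 3-(4-hydroxy-3-methoxy-2-oxocyclohex-3-en-1-yl)propanoate
Product: 8 methyl 3-(2,4-dihydroxy-3-methoxyphenyl)propanoate
Conditions: Pd/C (10 wt% Pd, 5 mol% Pd), triethylene glycol dimethyl ether, 190 °C, N2 sweep, slow addition of 7; work-up below 40 °C
Reagents that add atoms: none
Why: Heterogeneous palladium-catalysed dehydrogenative aromatization of a cyclohexane-1,3-dione to a resorcinol, driven by aromatic stabilization and by sweeping out H2, with the slow addition keeping the dione concentration low so that the released hydrogen is not transferred back to it; the methoxy group and the ester are untouched and the racemic C-1 becomes an arene carbon.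

Step 5
Reactants: 8 methyl 3-(2,4-dihydroxy-3-methoxyphenyl)propanoate; 9 octadecan-1-ol
Product: 10 octadecyl 3-(2,4-dihydroxy-3-methoxyphenyl)propanoate
Conditions: 9 (1.3 equiv), immobilized Candida antarctica lipase B, toluene–2-methylbutan-2-ol, 5 Å molecular sieves, 60 °C
Reagents that add atoms: none
Why: Lipase-catalysed transesterification through a serine acyl-enzyme, which accepts the 3-arylpropanoate acyl group and the primary alcohol 9 but not phenols, so neither O-acylation of the ring hydroxyls nor closure of the C-2 hydroxyl onto the ester should compete at 60 °C, while trapping of methanol pulls the equilibrium to 10.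

## Compound list

1 | methyl 4-methoxy-3-oxobutanoate | COCC(=O)CC(=O)OC | starting material
2 | methyl acrylate | C=CC(=O)OC | starting material
3 | dimethyl 2-(2-methoxyacetyl)pentanedioate (racemic mono-Michael adduct, not isolated) | COCC(=O)C(CCC(=O)OC)C(=O)OC | intermediate
4 | trimethyl 3-(2-methoxyacetyl)pentane-1,3,5-tricarboxylate | COCC(=O)C(CCC(=O)OC)(CCC(=O)OC)C(=O)OC | intermediate
5 | dimethyl 4-(2-methoxyacetyl)heptanedioate | COCC(=O)C(CCC(=O)OC)CCC(=O)OC | intermediate
6 | sodium 2-methoxy-4-(3-methoxy-3-oxopropyl)-3-oxocyclohex-1-en-1-olate (racemic, not isolated) | COC(=O)CCC1CCC([O-])=C(OC)C1=O.[Na+] | intermediate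
7 | methyl 3-(4-hydroxy-3-methoxy-2-oxocyclohex-3-en-1-yl)propanoate (racemic; enol form of the 1,3-dione) | COC(=O)CCC1CCC(O)=C(OC)C1=O | intermediate
8 | methyl 3-(2,4-dihydroxy-3-methoxyphenyl)propanoate | COC(=O)CCc1ccc(O)c(OC)c1O | intermediate
9 | octadecan-1-ol | CCCCCCCCCCCCCCCCCCO | starting material
10 | octadecyl 3-(2,4-dihydroxy-3-methoxyphenyl)propanoate | CCCCCCCCCCCCCCCCCCOC(=O)CCc1ccc(O)c(OC)c1O | target

## Step count and risks

Total step count: 5. Longest linear sequence: 5 steps (1 → 4 → 5 → 7 → 8 → 10).

Steps most likely to fail:

**Step 4 (aromatization).** Two processes may go wrong. Hydrogen released on the catalyst may be transferred to unreacted dione, which reduces it and costs a ring oxygen. At 190 °C the C-2 hydroxyl may also close onto the ester with loss of methanol. The fallback replaces catalytic dehydrogenation by a room-temperature silyl dienol ether oxidation; it sets out from 7 and returns at 8. Compound 7 would be silylated on both oxygens with Me3SiOTf (2.3 equiv) and Et3N in CH2Cl2 at 0 °C to give the conjugated bis-silyl dienol ether methyl 3-[3-methoxy-2,4-bis(trimethylsilyloxy)cyclohexa-2,4-dien-1-yl]propanoate F1, used crude. DDQ (1.1 equiv) with 2,4,6-collidine in benzene at rt should then remove the C-1 and C-6 hydrogens (hydride abstraction next to the dienol ether, then proton loss, the standard quinone aromatization of a cyclohexadiene) to give methyl 3-[3-methoxy-2,4-bis(trimethylsilyloxy)phenyl]propanoate F2. The silyl groups shield the electron-rich arene from over-oxidation. Methanol with a trace of HCl at rt cleaves both aryl silyl ethers to 8; in acidic methanol the ester stays open.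

**Step 3 (key Claisen closure).** Dieckmann closure between the two arms, or intermolecular condensation, may outrun equilibration to the dione enolate, and the very polar product may be lost on acidic work-up. The fallback closes the ring while only one ester arm is present, so that no Dieckmann ring is possible; it sets out from 1 and 2 and returns at 7. With one equivalent of 2 and NaOMe (2.2 equiv) in MeOH (rt, then reflux), 1 would undergo the one-pot Michael–Claisen sequence through mono-adduct 3, giving after acidification methyl 4-hydroxy-3-methoxy-2-oxocyclohex-3-ene-1-carboxylate F3. The dianion of F3 (LiN(iPr)2, 2.2 equiv, THF, −78 °C) should react at its less stabilized, ester-bearing carbon and add to 2, giving methyl 4-hydroxy-3-methoxy-1-(3-methoxy-3-oxopropyl)-2-oxocyclohex-3-ene-1-carboxylate F4. Krapcho removal of the ring carbomethoxy group (LiCl, wet DMSO, 140 °C) then gives 7.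

**Step 5 (ester exchange).** Acyl-enzyme formation may be slow because of the ortho-substituted arene, and incomplete methanol removal may stall the equilibrium. The fallback replaces acyl transfer by irreversible carboxylate alkylation; it sets out from 8 and returns at 10. Compound 8 would be saponified (LiOH, 4 equiv, degassed THF–H2O, rt; then cold 1 M HCl) to 3-(2,4-dihydroxy-3-methoxyphenyl)propanoic acid F5, used without heating. Its carboxylate alone would be alkylated with 1-bromooctadecane (1.05 equiv) and KHCO3 (1.1 equiv) in DMF at 50 °C. Hydrogencarbonate ionizes the acid but not the phenols, and the SN2 esterification cannot revert to a lactone equilibrium.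

## Further compounds

F1 | step 4 | methyl 3-[3-methoxy-2,4-bis(trimethylsilyloxy)cyclohexa-2,4-dien-1-yl]propanoate (racemic) | COC(=O)CCC1CC=C(O[Si](C)(C)C)C(OC)=C1O[Si](C)(C)C
F2 | step 4 | methyl 3-[3-methoxy-2,4-bis(trimethylsilyloxy)phenyl]propanoate | COC(=O)CCc1ccc(O[Si](C)(C)C)c(OC)c1O[Si](C)(C)C
F3 | step 3 | methyl 4-hydroxy-3-methoxy-2-oxocyclohex-3-ene-1-carboxylate (racemic; enol form of the 1,3-dione) | COC(=O)C1CCC(O)=C(OC)C1=O
F4 | step 3 | methyl 4-hydroxy-3-methoxy-1-(3-methoxy-3-oxopropyl)-2-oxocyclohex-3-ene-1-carboxylate (racemic) | COC(=O)CCC1(C(=O)OC)CCC(O)=C(OC)C1=O
F5 | step 5 | 3-(2,4-dihydroxy-3-methoxyphenyl)propanoic acid | OC(=O)CCc1ccc(O)c(OC)c1O
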